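**Assumptions.** (i) The target has no stereocentres, and the biaryl axis is drawn without a descriptor, so the product is the racemic or freely interconverting atropisomer mixture. (ii) In the Diels–Alder steps, 2-ethoxybenzoquinone reacts at its unsubstituted C=C with the diene's methoxy-bearing terminus bonding to the carbon next to the carbonyl that neighbours C–OEt. (iii) Bromination of the free peri-phenol occurs para to OH (at C8).

## Retrosynthetic overview
1. Disconnect the hindered C6–C8′ biaryl bond by Suzuki–Miyaura coupling into two 3-ethoxy-7-methyljuglone halves: an C6-boronate with a peri-OMe (9→10) and an C8-bromide with a free peri-OH (16).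
2. Each naphthoquinone is made by a Diels–Alder reaction of 2-ethoxy-1,4-benzoquinone (3) with a 1-methoxy-3-methylbutadiene, followed by DDQ aromatisation. The quinone ring exists first, then the benzo ring is formed, then the biaryl bond, and finally the peri-O-demethylation.
3. The C6 handle comes from a 2-bromo diene made from prenal. The C8 handle comes from para-bromination of the peri-phenol.

## Forward route

**Step 1**
Reactants: 1 catechol
Product: 2 2-ethoxyphenol
Conditions: EtBr, K2CO3, acetone, reflux (catechol in excess)
Reagents that add atoms: EtBr, CCBr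
Why: Williamson mono-O-ethylation; excess catechol limits diethylation, and no stereocentres arise.

**Step 2**
Reactants: 2 2-ethoxyphenol
Product: 3 2-ethoxy-1,4-benzoquinone
Conditions: Fremy's salt, KH2PO4 buffer, acetone/H2O, rt
Reagents that add atoms: water, O
Why: Teuber oxidation of a phenol with a free para position gives the p-quinone, and the new carbonyl oxygen comes from water.

**Step 3**
Reactants: 4 prenal (3-methylbut-2-enal)
Product: 5 2-bromo-3-methylbut-2-enal
Conditions: (i) Br2, CH2Cl2, 0 °C; (ii) Et3N, 0 °C→rt
Reagents that add atoms: Br2, BrBr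
Why: Bromine adds across the alkene, then E1cB loss of HBr restores the enal, which places Br at the α-carbon (the future C6).

**Step 4**
Reactants: 5 2-bromo-3-methylbut-2-enal
Product: 6 2-bromo-1,1-dimethoxy-3-methylbut-2-ene
Conditions: HC(OMe)3, MeOH, cat. TsOH, rt
Reagents that add atoms: trimethyl orthoformate, COC(OC)OC; methanol, CO
Why: Acid-catalysed acetalisation protects the aldehyde and prepares it for enol-ether formation.

**Step 5**
Reactants: 6 acetal
Product: 7 (Z)-2-bromo-1-methoxy-3-methylbuta-1,3-diene
Conditions: TMSOTf, i-Pr2NEt, CH2Cl2, −78→0 °C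
Reagents that add atoms: none
Why: Gassman-type silylative ionisation of the acetal and γ-deprotonation give the dienyl methyl ether; both γ-methyls are equivalent, so only one diene forms.

**Step 6**
Reactants: 3 2-ethoxy-1,4-benzoquinone; 7 bromo diene
Product: 8 cis-fused Diels–Alder adduct
Conditions: PhMe, BHT, 80 °C
Reagents that add atoms: none
Why: Diels–Alder reaction (endo, suprafacial) on the more electrophilic unsubstituted C=C of the quinone; the matched regiochemistry puts OMe at C5 and OEt at C3. The three new sp3 centres (C4a, C5, C8a) are racemic and are all destroyed in Step 7.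

**Step 7**
Reactants: 8 adduct
Product: 9 6-bromo-3-ethoxy-5-methoxy-7-methylnaphthalene-1,4-dione
Conditions: DDQ (2.4 equiv), 1,4-dioxane, 90 °C
Reagents that add atoms: none
Why: Enolisation to the dihydro-hydroquinone, oxidation to the quinone and hydride abstraction at the OMe-stabilised C5–H aromatise the ring, so the vinylic Br and peri-OMe are retained and no stereocentre remains.

**Step 8**
Reactants: 9 aryl bromide
Product: 10 6-(pinacolboryl)-3-ethoxy-5-methoxy-7-methylnaphthalene-1,4-dione
Conditions: B2pin2, Pd(OAc)2/XPhos, KOAc, dioxane, 90 °C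
Reagents that add atoms: B2pin2, CC1(C)OB(OC1(C)C)B1OC(C)(C)C(C)(C)O1
Why: Miyaura borylation with a weak base limits protodeboronation and premature coupling.

**Step 9**
Reactants: 4 prenal
Product: 11 prenal dimethyl acetal (1,1-dimethoxy-3-methylbut-2-ene)
Conditions: HC(OMe)3, MeOH, cat. TsOH, rt
Reagents that add atoms: trimethyl orthoformate, COC(OC)OC; methanol, CO
Why: Acetalisation as in Step 4.

**Step 10**
Reactants: 11 acetal
Product: 12 (E)-1-methoxy-3-methylbuta-1,3-diene
Conditions: TMSOTf, i-Pr2NEt, CH2Cl2, −78→0 °C
Reagents that add atoms: none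
Why: Same enol-ether-forming elimination as Step 5, giving the unbrominated diene.

**Step 11**
Reactants: 3 2-ethoxy-1,4-benzoquinone; 12 diene
Product: 13 cis-fused Diels–Alder adduct
Conditions: PhMe, BHT, 80 °C
Reagents that add atoms: none
Why: Same regiochemically matched, endo Diels–Alder reaction as Step 6; the stereocentres are again destroyed in Step 12.

**Step 12**
Reactants: 13 adduct
Product: 14 3-ethoxy-5-methoxy-7-methylnaphthalene-1,4-dione
Conditions: DDQ (2.4 equiv), 1,4-dioxane, 90 °C
Reagents that add atoms: none
Why: Dehydrogenative aromatisation as in Step 7.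

**Step 13**
Reactants: 14 methyl ether
Product: 15 3-ethoxy-5-hydroxy-7-methylnaphthalene-1,4-dione
Conditions: BCl3, CH2Cl2, −78→0 °C, then aqueous workup
Reagents that add atoms: none
Why: BCl3 cleaves the peri-methyl ether selectively by chelation to the neighbouring carbonyl, and the vinylogous OEt is not in that chelate.

**Step 14**
Reactants: 15 phenol
Product: 16 8-bromo-3-ethoxy-5-hydroxy-7-methylnaphthalene-1,4-dione
Conditions: NBS (1.05 equiv), MeCN, 0 °C→rt
Reagents that add atoms: NBS, O=C1CCC(=O)N1Br
Why: Electrophilic aromatic bromination goes para to the phenol (naphthol C4-type position), as for 1-hydroxyanthraquinone.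

**Step 15**
Reactants: 10 boronate; 16 aryl bromide
Product: 17 6,8′-linked bis-quinone (one peri-OMe, one peri-OH)
Conditions: Pd2(dba)3, SPhos, K3PO4, PhMe/H2O (10:1), 100 °C
Reagents that add atoms: none
Why: Suzuki–Miyaura coupling with a bulky biaryl phosphine forms the tetra-ortho-substituted biaryl bond, and no stereocentre is set (the axis is racemic).

**Step 16**
Reactants: 17 bis-quinone
Product: 18 3,3′-diethoxyisodiospyrin (target)
Conditions: BCl3 (2 equiv), CH2Cl2, −78→0 °C
Reagents that add atoms: none
Why: Chelation-controlled peri-demethylation of the remaining OMe gives the second free 5-OH.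

## Compound list
1 | catechol | Oc1ccccc1O | starting material
2 | 2-ethoxyphenol | CCOc1ccccc1O | intermediate
3 | 2-ethoxy-1,4-benzoquinone | CCOC1=CC(=O)C=CC1=O | intermediate
4 | prenal (3-methylbut-2-enal) | CC(C)=CC=O | starting material
5 | 2-bromo-3-methylbut-2-enal | CC(C)=C(Br)C=O | intermediate
6 | 2-bromo-1,1-dimethoxy-3-methylbut-2-ene | COC(OC)C(Br)=C(C)C | intermediate
7 | (Z)-2-bromo-1-methoxy-3-methylbuta-1,3-diene | CO/C=C(\Br)/C(C)=C | intermediate
8 | bromo Diels–Alder adduct (racemic, cis-fused; sp3 centres not defined) | O=C1C=C(OCC)C(=O)C2C1CC(C)=C(Br)C2OC | intermediate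
9 | 6-bromo-3-ethoxy-5-methoxy-7-methylnaphthalene-1,4-dione | CCOC1=CC(=O)c2cc(C)c(Br)c(OC)c2C1=O | intermediate
10 | 6-Bpin analogue of 9 | CCOC1=CC(=O)c2cc(C)c(B3OC(C)(C)C(C)(C)O3)c(OC)c2C1=O | intermediate
11 | prenal dimethyl acetal | COC(OC)C=C(C)C | intermediate
12 | (E)-1-methoxy-3-methylbuta-1,3-diene | CO/C=C/C(C)=C | intermediate
13 | Diels–Alder adduct (racemic, cis-fused; sp3 centres not defined) | O=C1C=C(OCC)C(=O)C2C1CC(C)=CC2OC | intermediate
14 | 3-ethoxy-5-methoxy-7-methylnaphthalene-1,4-dione | CCOC1=CC(=O)c2cc(C)cc(OC)c2C1=O | intermediate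
15 | 3-ethoxy-5-hydroxy-7-methylnaphthalene-1,4-dione | CCOC1=CC(=O)c2cc(C)cc(O)c2C1=O | intermediate
16 | 8-bromo-3-ethoxy-5-hydroxy-7-methylnaphthalene-1,4-dione | CCOC1=CC(=O)c2c(Br)c(C)cc(O)c2C1=O | intermediate
17 | 6,8′-bis-quinone (mono-OMe) | CCOC1=CC(=O)c2cc(C)c(-c3c(C)cc(O)c4c3C(=O)C=C(OCC)C4=O)c(OC)c2C1=O | intermediate
18 | 3,3′-diethoxyisodiospyrin | CCOC1=CC(=O)c2cc(C)c(-c3c(C)cc(O)c4c3C(=O)C=C(OCC)C4=O)c(O)c2C1=O | target

## Step count
Total steps: 16. Longest linear sequence: 8 (for example 4→5→6→7→8→10→15→16 counting Steps 3, 4, 5, 6, 7, 8, 15, 16, or Steps 9–16 on the other branch).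

## Three steps most likely to fail
1. **Steps 6 and 11 (Diels–Alder regiochemistry).** 2-Ethoxybenzoquinone could give the wrong regioisomer, with OEt next to the carbonyl that is not peri to O5.
   - Fallback: run the Diels–Alder with plain p-benzoquinone, which has no regiochemical issue. Then introduce OEt on the 7-methyljuglone monomers by Lewis-acid-promoted ethanol conjugate addition and reoxidation (or by bromination and ethoxide substitution), separating the C2 and C3 isomers.
2. **Step 14 (C8 bromination).** Bromination could occur at C6 or at the vinylogous-ester C2–H instead of C8.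
   - Fallback: build the C8 handle through oxygen. Use a 1,4-dioxygenated diene (for example 4-benzyloxy-1-methoxy-2-methylbutadiene) in the Diels–Alder reaction. After aromatisation, debenzylate and convert the C8-OH to a triflate to use as the Suzuki electrophile.
3. **Step 15 (hindered quinone–quinone Suzuki coupling).** Protodeboronation, quinone reduction or OEt attack by base could compete with the coupling.
   - Fallback: change the oxidation state at the coupling stage. Reduce both halves to hydroquinone dimethyl ethers, couple the electron-rich naphthalenes, then oxidise with CAN and demethylate with BCl3.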